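**Strategy.** Ring B (C5–C10) carries the C6 oxygen and the spiro ether carbon C9 in a 1,4-relationship, so it is read as the Diels–Alder adduct of a 2-silyloxydiene (C7=C6–C5=C10, from β-cyclocitral) and a captodative exocyclic enone: ring C as a (Z)-2-ethylidene-oxolan-3-one. One cycloaddition closes ring B, makes C7–C8 and C9–C10 and sets C8, C9 and quaternary C10. The dienophile already holds C13 (Sharpless epoxidation) with an ethynyl and a silyloxymethyl arm; C13 steers the π-face, and the two arms later close ring D by alkynol cycloisomerisation. The C11 ketone is removed, C6 is reduced and acetylated.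

Key step: step 10

Remark: labdane numbering is used for all intermediates (C17 = methyl on C8, C20 = methyl on C10, ring C = C9/C11/C12/C13/O, ring D = C13/C14/C15/O/C16; α = face opposite to C20). The target is taken as (5S,6R,8R,9R,10S,13R)-6β-acetoxy-9α,13;15,16-diepoxylabd-14-ene, as its SMILES encodes. Compounds 1, 5 and 6 are assumed to be commercial.

**Diene (steps 1–3)**

Step 1
Reactants: 1 β-cyclocitral
Product: 2 1-(2,6,6-trimethylcyclohex-1-en-1-yl)ethan-1-ol (racemic)
Conditions: MeLi, Et2O, −78 → 0 °C; aq. NH4Cl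
Reagents that add atoms: methyllithium, [Li]C
Why: 1,2-addition of an organolithium to the hindered conjugated aldehyde should be clean, and the racemic carbinol centre is removed in step 2.

Step 2
Reactants: 2 1-(2,6,6-trimethylcyclohex-1-en-1-yl)ethan-1-ol
Product: 3 1-(2,6,6-trimethylcyclohex-1-en-1-yl)ethan-1-one
Conditions: Dess–Martin periodinane, CH2Cl2, rt
Reagents that add atoms: none
Why: Dess–Martin oxidation of a secondary allylic alcohol gives the enone under neutral conditions that should not move the ring double bond.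

Step 3
Reactants: 3 1-(2,6,6-trimethylcyclohex-1-en-1-yl)ethan-1-one
Product: 4 tert-butyldimethyl{[1-(2,6,6-trimethylcyclohex-1-en-1-yl)ethenyl]oxy}silane
Conditions: LDA, THF, −78 °C; TBSCl, DMPU, −78 °C → rt
Reagents that add atoms: tert-butyldimethylsilyl chloride, CC(C)(C)[Si](C)(C)Cl
Why: Kinetic deprotonation of the acetyl CH3 gives the cross-conjugated lithium enolate, and O-silylation should give the 2-silyloxydiene.

**Dienophile (steps 4–9)**

Step 4
Reactants: 5 2-bromoprop-2-en-1-ol; 6 ethynyltri(propan-2-yl)silane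
Product: 7 2-methylidene-4-[tri(propan-2-yl)silyl]but-3-yn-1-ol
Conditions: Pd(PPh3)2Cl2 (2 mol %), CuI (4 mol %), i-Pr2NH, THF, rt
Reagents that add atoms: none
Why: Sonogashira coupling of a vinyl bromide with a terminal alkyne tolerates the free allylic alcohol.

Step 5
Reactants: 7 2-methylidene-4-[tri(propan-2-yl)silyl]but-3-yn-1-ol
Product: 8 (R)-(2-{[tri(propan-2-yl)silyl]ethynyl}oxiran-2-yl)methanol
Conditions: Ti(Oi-Pr)4, D-(−)-DIPT, t-BuOOH, 4 Å MS, CH2Cl2, −20 °C
Reagents that add atoms: tert-butyl hydroperoxide, CC(C)(C)OO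
Why: Sharpless asymmetric epoxidation of a 2-substituted allylic alcohol with the D-(−)-tartrate ligand should deliver oxygen to the face that gives the (R)-epoxy alcohol, and this reagent-controlled quaternary centre becomes C13.

Step 6
Reactants: 8 (R)-(2-{[tri(propan-2-yl)silyl]ethynyl}oxiran-2-yl)methanol
Product: 9 (S)-tert-butyl[(2-{[tri(propan-2-yl)silyl]ethynyl}oxiran-2-yl)methoxy]diphenylsilane
Conditions: TBDPSCl, imidazole, DMF, 0 °C → rt
Reagents that add atoms: tert-butyldiphenylsilyl chloride, CC(C)(C)[Si](Cl)(c1ccccc1)c1ccccc1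
Why: Silylation of the primary alcohol gives an acid- and base-stable ether (the descriptor changes by priority only) that later serves as the bulky arm at C13.

Step 7
Reactants: 9 (S)-tert-butyl[(2-{[tri(propan-2-yl)silyl]ethynyl}oxiran-2-yl)methoxy]diphenylsilane
Product: 10 (3R)-3-{[(tert-butyldiphenylsilyl)oxy]methyl}-1-[tri(propan-2-yl)silyl]hexa-1,5-diyn-3-ol
Conditions: LiC≡CH·H2NCH2CH2NH2, DMSO, rt; aq. NH4Cl
Reagents that add atoms: lithium acetylide (ethylenediamine complex), [Li]C#C
Why: SN2 opening of the 2,2-disubstituted epoxide at its CH2 terminus by the acetylide leaves the quaternary centre untouched and gives the tertiary homopropargylic alcohol.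

Step 8
Reactants: 10 (3R)-3-{[(tert-butyldiphenylsilyl)oxy]methyl}-1-[tri(propan-2-yl)silyl]hexa-1,5-diyn-3-ol
Product: 11 (5R)-5-{[(tert-butyldiphenylsilyl)oxy]methyl}-5-{[tri(propan-2-yl)silyl]ethynyl}oxolan-3-one
Conditions: Ph3PAuNTf2 (5 mol %), 3,5-dichloropyridine N-oxide, MsOH, ClCH2CH2Cl, rt
Reagents that add atoms: 3,5-dichloropyridine N-oxide, [O-][n+]1cc(Cl)cc(Cl)c1
Why: Gold-catalysed N-oxide oxidation of the terminal alkyne gives an α-oxo gold carbene at the terminal carbon, which the tertiary hydroxyl traps by intramolecular O–H insertion to close ring C as an oxolan-3-one, while the silyl-capped internal alkyne should stay inert.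

Step 9
Reactants: 11 (5R)-5-{[(tert-butyldiphenylsilyl)oxy]methyl}-5-{[tri(propan-2-yl)silyl]ethynyl}oxolan-3-one
Product: 14 (2Z,5R)-2-ethylidene-5-{[(tert-butyldiphenylsilyl)oxy]methyl}-5-{[tri(propan-2-yl)silyl]ethynyl}oxolan-3-one, via aldol adduct 12 (not isolated), via mesylate 13 (not isolated)
Conditions: LiHMDS, THF, −78 °C; MeCHO; then MsCl, Et3N, −78 → 25 °C
Reagents that add atoms: acetaldehyde, CC=O
Why: Directed aldol condensation in which the base should deprotonate C2 (O–CH2–C=O, the future C9) because C4 is shielded by the adjacent quaternary C5, and mesylation with E1cB elimination should give the thermodynamically preferred Z-alkene (methyl anti to the carbonyl).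

**Union and endgame (steps 10–15)**

Step 10
Reactants: 4 tert-butyldimethyl{[1-(2,6,6-trimethylcyclohex-1-en-1-yl)ethenyl]oxy}silane; 14 (2Z,5R)-2-ethylidene-5-{[(tert-butyldiphenylsilyl)oxy]methyl}-5-{[tri(propan-2-yl)silyl]ethynyl}oxolan-3-one
Product: 15 (8R,9R,10S,13R)-6-[(tert-butyldimethylsilyl)oxy]-16-[(tert-butyldiphenylsilyl)oxy]-9α,13-epoxy-15-[tri(propan-2-yl)silyl]labd-5-en-14-yn-11-one
Conditions: 4 (1.5 equiv), Tf2NH (10 mol %), CH2Cl2, −78 → −20 °C; Et3N quench
Reagents that add atoms: none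
Why: Triflimide protonates a little diene to give TBSNTf2, which silylates the C11 carbonyl of 14; C7 of the diene then adds to C8 and the resulting C9 silyl enol ether closes onto the C10 terminus of the silyloxy-allyl cation (asynchronous [4+2], at the limit Mukaiyama–Michael then Michael with silyl transfer), which releases the C5=C6 TBS enol ether and the silyl cation for turnover. The closest known reaction type is the strong-acid-promoted (AlBr3/AlMe3 or Tf2NH) Diels–Alder reaction of hindered 2-silyloxydienes with hindered enones that builds vicinal quaternary carbons, together with the cycloadditions of aurone-type 2-alkylidene-furan-3-ones. Ring B is closed by intermolecular [4+2] cycloaddition (in the stepwise limit a 6-endo-trig attack of C9 on C10). C8 against C9 follows from the Z geometry of the dienophile (suprafacial addition, C17 cis to the ring oxygen); C9 against C13 from approach to the face that carries the slim ethynyl arm, anti to CH2OTBDPS; C10 against C9 from the carbonyl-exo orientation, which keeps the silylated C11 carbonyl away from the C4 gem-dimethyl and C6 silyloxy groups under the diene. The step needs regioselectivity (nucleophilic C7 to the β-carbon C8, secured by the 2-silyloxy group and the enone polarisation), exo selectivity and π-facial selectivity as described, and any O-closure to a dihydropyran (hetero-Diels–Alder) should be reversible under the acid and drain to the carbocycle.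

Step 11
Reactants: 15 (8R,9R,10S,13R)-6-[(tert-butyldimethylsilyl)oxy]-16-[(tert-butyldiphenylsilyl)oxy]-9α,13-epoxy-15-[tri(propan-2-yl)silyl]labd-5-en-14-yn-11-one
Product: 17 (8R,9R,10S,13R)-6-[(tert-butyldimethylsilyl)oxy]-16-[(tert-butyldiphenylsilyl)oxy]-9α,13-epoxy-15-[tri(propan-2-yl)silyl]labd-5-en-14-yne, via tosylhydrazone 16 (not isolated)
Conditions: TsNHNH2, EtOH, 60 °C; evaporate; catecholborane, CHCl3, 0 °C; NaOAc·3H2O, reflux
Reagents that add atoms: none
Why: Reductive deoxygenation through the tosylhydrazone (hydride addition to C=N, loss of sulfinate, loss of N2 from the diazene) works without strong base, and the hindered TBS enol ether keeps C6 masked so that only C11 reacts.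

Step 12
Reactants: 17 (8R,9R,10S,13R)-6-[(tert-butyldimethylsilyl)oxy]-16-[(tert-butyldiphenylsilyl)oxy]-9α,13-epoxy-15-[tri(propan-2-yl)silyl]labd-5-en-14-yne
Product: 18 (5S,8R,9R,10S,13R)-9α,13-epoxy-16-hydroxylabd-14-yn-6-one
Conditions: TBAF (5 equiv), THF, 0 °C → rt; aq. NH4Cl
Reagents that add atoms: none
Why: Fluoride cleaves the enol ether, the primary silyl ether and the alkynyl silane in one operation, and protonation of the C6 enolate at C5 under equilibrating conditions should give the trans-decalone (5α-H).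

Step 13
Reactants: 18 (5S,8R,9R,10S,13R)-9α,13-epoxy-16-hydroxylabd-14-yn-6-one
Product: 19 (5S,8R,9R,10S,13R)-9α,13;15,16-diepoxylabd-14-en-6-one
Conditions: W(CO)6 (25 mol %), Et3N, THF, hν (350 nm), 60 °C
Reagents that add atoms: none
Why: Alkynol cycloisomerisation through a tungsten vinylidene puts the C16 oxygen on the terminal carbon C15 (endo mode) to give the 2,3-dihydrofuran ring D, helped by the quaternary C13 and run in amine so that the acid-labile enol ether survives.

Step 14
Reactants: 19 (5S,8R,9R,10S,13R)-9α,13;15,16-diepoxylabd-14-en-6-one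
Product: 20 (5S,6R,8R,9R,10S,13R)-9α,13;15,16-diepoxylabd-14-en-6β-ol
Conditions: NaBH4, MeOH–THF, 0 °C → rt
Reagents that add atoms: none
Why: Hydride should attack C6 from the α-face because the β-face is blocked by the axial 4β- and 10β-methyl groups, which gives the axial 6β-alcohol.

Step 15
Reactants: 20 (5S,6R,8R,9R,10S,13R)-9α,13;15,16-diepoxylabd-14-en-6β-ol
Product: 21 (5S,6R,8R,9R,10S,13R)-6β-acetoxy-9α,13;15,16-diepoxylabd-14-ene (CNP0242014.1)
Conditions: Ac2O, DMAP, Et3N, CH2Cl2, rt; chromatography on Et3N-deactivated silica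
Reagents that add atoms: acetic anhydride, CC(=O)OC(C)=O
Why: DMAP-catalysed acylation should acetylate the hindered axial alcohol under basic conditions that leave the acid-labile spiro enol ether intact.

**Compound list**

1 | β-cyclocitral (2,6,6-trimethylcyclohex-1-ene-1-carbaldehyde) | CC1=C(C=O)C(C)(C)CCC1 | starting material
2 | 1-(2,6,6-trimethylcyclohex-1-en-1-yl)ethan-1-ol (racemic) | CC(O)C1=C(C)CCCC1(C)C | intermediate
3 | 1-(2,6,6-trimethylcyclohex-1-en-1-yl)ethan-1-one | CC(=O)C1=C(C)CCCC1(C)C | intermediate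
4 | tert-butyldimethyl{[1-(2,6,6-trimethylcyclohex-1-en-1-yl)ethenyl]oxy}silane | C=C(O[Si](C)(C)C(C)(C)C)C1=C(C)CCCC1(C)C | intermediate
5 | 2-bromoprop-2-en-1-ol | OCC(Br)=C | starting material
6 | ethynyltri(propan-2-yl)silane | C#C[Si](C(C)C)(C(C)C)C(C)C | starting material
7 | 2-methylidene-4-[tri(propan-2-yl)silyl]but-3-yn-1-ol | OCC(=C)C#C[Si](C(C)C)(C(C)C)C(C)C | intermediate
8 | (R)-(2-{[tri(propan-2-yl)silyl]ethynyl}oxiran-2-yl)methanol | C1[C@](CO)(C#C[Si](C(C)C)(C(C)C)C(C)C)O1 | intermediate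
9 | (S)-tert-butyl[(2-{[tri(propan-2-yl)silyl]ethynyl}oxiran-2-yl)methoxy]diphenylsilane | C1[C@](CO[Si](c2ccccc2)(c2ccccc2)C(C)(C)C)(C#C[Si](C(C)C)(C(C)C)C(C)C)O1 | intermediate
10 | (3R)-3-{[(tert-butyldiphenylsilyl)oxy]methyl}-1-[tri(propan-2-yl)silyl]hexa-1,5-diyn-3-ol | C#CC[C@](CO[Si](c1ccccc1)(c1ccccc1)C(C)(C)C)(C#C[Si](C(C)C)(C(C)C)C(C)C)O | intermediate
11 | (5R)-5-{[(tert-butyldiphenylsilyl)oxy]methyl}-5-{[tri(propan-2-yl)silyl]ethynyl}oxolan-3-one | O=C1CO[C@@](CO[Si](c2ccccc2)(c2ccccc2)C(C)(C)C)(C#C[Si](C(C)C)(C(C)C)C(C)C)C1 | intermediate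
12 | (5R)-2-(1-hydroxyethyl)-5-{[(tert-butyldiphenylsilyl)oxy]methyl}-5-{[tri(propan-2-yl)silyl]ethynyl}oxolan-3-one (aldol adduct, diastereomer mixture, lithium alkoxide in the flask) | CC(O)C1O[C@@](CO[Si](c2ccccc2)(c2ccccc2)C(C)(C)C)(C#C[Si](C(C)C)(C(C)C)C(C)C)CC1=O | intermediate (not isolated)
13 | methanesulfonate of 12 | CC(OS(C)(=O)=O)C1O[C@@](CO[Si](c2ccccc2)(c2ccccc2)C(C)(C)C)(C#C[Si](C(C)C)(C(C)C)C(C)C)CC1=O | intermediate (not isolated)
14 | (2Z,5R)-2-ethylidene-5-{[(tert-butyldiphenylsilyl)oxy]methyl}-5-{[tri(propan-2-yl)silyl]ethynyl}oxolan-3-one | C/C=C1\O[C@@](CO[Si](c2ccccc2)(c2ccccc2)C(C)(C)C)(C#C[Si](C(C)C)(C(C)C)C(C)C)CC1=O | intermediate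
15 | (8R,9R,10S,13R)-6-[(tert-butyldimethylsilyl)oxy]-16-[(tert-butyldiphenylsilyl)oxy]-9α,13-epoxy-15-[tri(propan-2-yl)silyl]labd-5-en-14-yn-11-one | CC(C)(C)[Si](C)(C)OC=1C[C@@H](C)[C@]2(C(=O)C[C@](CO[Si](c3ccccc3)(c3ccccc3)C(C)(C)C)(C#C[Si](C(C)C)(C(C)C)C(C)C)O2)[C@@]2(C)CCCC(C)(C)C2=1 | intermediate
16 | 11-(4-methylbenzenesulfonyl)hydrazone of 15 | CC(C)(C)[Si](C)(C)OC=1C[C@@H](C)[C@]2(C(=NNS(=O)(=O)c3ccc(C)cc3)C[C@](CO[Si](c3ccccc3)(c3ccccc3)C(C)(C)C)(C#C[Si](C(C)C)(C(C)C)C(C)C)O2)[C@@]2(C)CCCC(C)(C)C2=1 | intermediate (not isolated)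
17 | (8R,9R,10S,13R)-6-[(tert-butyldimethylsilyl)oxy]-16-[(tert-butyldiphenylsilyl)oxy]-9α,13-epoxy-15-[tri(propan-2-yl)silyl]labd-5-en-14-yne | CC(C)(C)[Si](C)(C)OC=1C[C@@H](C)[C@]2(CC[C@](CO[Si](c3ccccc3)(c3ccccc3)C(C)(C)C)(C#C[Si](C(C)C)(C(C)C)C(C)C)O2)[C@@]2(C)CCCC(C)(C)C2=1 | intermediate
18 | (5S,8R,9R,10S,13R)-9α,13-epoxy-16-hydroxylabd-14-yn-6-one | O=C1C[C@@H](C)[C@]2(CC[C@](CO)(C#C)O2)[C@@]2(C)CCCC(C)(C)[C@H]12 | intermediate
19 | (5S,8R,9R,10S,13R)-9α,13;15,16-diepoxylabd-14-en-6-one | O=C1C[C@@H](C)[C@]2(CC[C@]3(C=COC3)O2)[C@@]2(C)CCCC(C)(C)[C@H]12 | intermediate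
20 | (5S,6R,8R,9R,10S,13R)-9α,13;15,16-diepoxylabd-14-en-6β-ol | O[C@@H]1C[C@@H](C)[C@]2(CC[C@]3(C=COC3)O2)[C@@]2(C)CCCC(C)(C)[C@H]12 | intermediate
21 | (5S,6R,8R,9R,10S,13R)-6β-acetoxy-9α,13;15,16-diepoxylabd-14-ene (CNP0242014.1) | CC(=O)O[C@@H]1C[C@@H](C)[C@]2(CC[C@]3(C=COC3)O2)[C@@]2(C)CCCC(C)(C)[C@H]12 | target

**Totals.** Total step count: 15. Longest linear sequence: 12 steps (5 → 21, steps 4–15).

**Steps most likely to fail**

Step 10. The second bond, between the two fully substituted carbons C9 and C10, may not close, so that the reaction stops at the Michael stage or at the O-closed dihydropyran. The carbonyl-endo orientation may compete, and the acid may ionise the tertiary propargylic C13–O bond. The fallback changes the mechanism to an anionic double Michael reaction and sets out from ketone 3 and dienophile 14. LDA (THF, −78 °C) deprotonates 3 at the acetyl methyl group, the lithium dienolate adds through C7 to C8 of 14, and on warming the furanone enolate closes onto C10 of the enone. This gives the lithium C5=C6 enolate of the adduct F1, which is silylated in the same flask with TBSCl/DMPU. The fallback comes back to the route at 15.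

Step 9. Enolisation may go toward C4 (the future C12) instead of C2, which would put the ethylidene group on the wrong side of the ketone; acetaldehyde may also self-condense. The fallback fixes the position by construction and sets out from diynol 10. Double deprotonation (n-BuLi, 2.2 equiv) and addition of acetaldehyde gives (3R)-3-{[(tert-butyldiphenylsilyl)oxy]methyl}-1-[tri(propan-2-yl)silyl]octa-1,5-diyne-3,7-diol F2. A gold-catalysed Meyer–Schuster rearrangement of the secondary propargylic alcohol gives the (E)-enone F3. Nucleophilic epoxidation (t-BuOOH, DBU) gives the epoxy ketone F4, in which the tertiary alkoxide opens the epoxide at the carbon α to the ketone (5-exo-tet). The fallback comes back to the route at aldol adduct 12, which is mesylated and eliminated to 14 as in step 9.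

Step 11. Hydrazone formation at the ketone next to the spiro centre may be slow, the diazene may fragment with β-elimination of the ring oxygen (C9–O cleavage), and the enol ether may hydrolyse during the sequence. The fallback is a radical deoxygenation and sets out from 15. NaBH4 gives the 11-alcohol F5, NaH/CS2/MeI gives the S-methyl xanthate F6, and Bu3SnH/AIBN in toluene at 80 °C (Barton–McCombie) removes the oxygen. The fallback comes back to the route at 17.

**Further compounds**

F1 | step 10 | lithium C5=C6 enolate of the 6,11-dione adduct | [Li]OC=1C[C@@H](C)[C@]2(C(=O)C[C@](CO[Si](c3ccccc3)(c3ccccc3)C(C)(C)C)(C#C[Si](C(C)C)(C(C)C)C(C)C)O2)[C@@]2(C)CCCC(C)(C)C2=1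
F2 | step 9 | (3R)-3-{[(tert-butyldiphenylsilyl)oxy]methyl}-1-[tri(propan-2-yl)silyl]octa-1,5-diyne-3,7-diol | CC(O)C#CC[C@](CO[Si](c1ccccc1)(c1ccccc1)C(C)(C)C)(C#C[Si](C(C)C)(C(C)C)C(C)C)O
F3 | step 9 | (2E,6R)-6-hydroxy-6-{[(tert-butyldiphenylsilyl)oxy]methyl}-8-[tri(propan-2-yl)silyl]oct-2-en-7-yn-4-one | C/C=C/C(=O)C[C@](CO[Si](c1ccccc1)(c1ccccc1)C(C)(C)C)(C#C[Si](C(C)C)(C(C)C)C(C)C)O
F4 | step 9 | 2,3-epoxide of F3 (trans, diastereomer mixture) | CC1OC1C(=O)C[C@](CO[Si](c2ccccc2)(c2ccccc2)C(C)(C)C)(C#C[Si](C(C)C)(C(C)C)C(C)C)O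
F5 | step 11 | 11-alcohol from 15 | CC(C)(C)[Si](C)(C)OC=1C[C@@H](C)[C@]2(C(O)C[C@](CO[Si](c3ccccc3)(c3ccccc3)C(C)(C)C)(C#C[Si](C(C)C)(C(C)C)C(C)C)O2)[C@@]2(C)CCCC(C)(C)C2=1
F6 | step 11 | O-(11-yl) S-methyl xanthate of F5 | CC(C)(C)[Si](C)(C)OC=1C[C@@H](C)[C@]2(C(OC(=S)SC)C[C@](CO[Si](c3ccccc3)(c3ccccc3)C(C)(C)C)(C#C[Si](C(C)C)(C(C)C)C(C)C)O2)[C@@]2(C)CCCC(C)(C)C2=1
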